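Numbering: ring C1 (angelate), C3 (methyl), C4 (hydroxyl), C6 (side chain); chain C7 (methyl), C8, C9 (acetate), C10=C11. Everything rests on making C7–CH3 and C8–C9 in one operation from a vinyl group on ring carbon C6. Zirconium-catalysed face-selective methylalumination puts methyl on the internal vinyl carbon (C7, new stereocentre) and aluminium on C8; the alane is acylated in the same flask by 3-methylbut-2-enoyl chloride, giving the full skeleton as the C9 enone. The feature exploited is this monosubstituted C6 vinyl group, the only alkene of the precursor, a trans-2-vinylcyclohexyl triethylsilyl ether bearing the C3 methyl and axial C4 tert-butyldimethylsilyl ether, all ring stereocentres set.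

Key step: step 8

Remark (assumption on the chemistry): the facial sense of each chiral catalyst is taken from its standard substrates, with the alkenyl group in the place of the aryl or large group, and 1 is taken as a commercial compound.

Step 1
Reactants: 1 1,4-dioxaspiro[4.5]dec-6-en-8-one
Product: 2 (8R)-1,4-dioxaspiro[4.5]dec-6-en-8-ol
Conditions: RuCl(p-cymene)[(R,R)-TsDPEN] (1 mol%), HCO2Na, Bu4NCl, CH2Cl2–H2O, rt
Reagents that add atoms: none
Why: Noyori asymmetric transfer hydrogenation reduces the enone carbonyl in the 1,2-sense, and with the (R,R)-ligand the ring alkene takes the place of the aryl group of the standard substrates, so hydride should arrive on the face that gives the (R)-carbinol, the future C1.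

Step 2
Reactants: 2 (8R)-1,4-dioxaspiro[4.5]dec-6-en-8-ol
Product: 3 (4R)-4-hydroxycyclohex-2-en-1-one
Conditions: 10% aq. (CO2H)2 on SiO2, CH2Cl2, rt
Reagents that add atoms: water, O
Why: Acid-catalysed ketal hydrolysis on wet silica unmasks the C4 ketone in conjugation with the C5=C6 alkene under conditions too mild to ionise the allylic carbinol, so C1 is untouched and the product is recovered by filtration without aqueous extraction.

Step 3
Reactants: 3 (4R)-4-hydroxycyclohex-2-en-1-one
Product: 4 (4R)-4-(triethylsilyloxy)cyclohex-2-en-1-one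
Conditions: Et3SiCl, imidazole, CH2Cl2, 0 °C
Reagents that add atoms: chlorotriethylsilane, CC[Si](Cl)(CC)CC
Why: Imidazole-promoted silylation of a secondary alcohol installs the triethylsilyl ether, chosen because it is the silyl group that is removed first at the end.

Step 4
Reactants: 4 (4R)-4-(triethylsilyloxy)cyclohex-2-en-1-one
Product: 6 (4R,6R)-6-methyl-4-(triethylsilyloxy)cyclohex-2-en-1-one, via lithium dienolate 5 (not isolated)
Conditions: LiN(i-Pr)2, THF, −78 °C; MeI, −78→−40 °C
Reagents that add atoms: iodomethane, CI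
Why: Kinetic deprotonation of the enone occurs at the α′ carbon (C3) and enolate alkylation with MeI should take place by axial attack anti to the C1 silyloxy group, giving mainly the trans isomer, whose C3 configuration is provisional and is corrected in step 5 (any cis epimer is removed by chromatography).

Step 5
Reactants: 6 (4R,6R)-6-methyl-4-(triethylsilyloxy)cyclohex-2-en-1-one; 7 vinylmagnesium bromide
Product: 9 (2S,4R,5S)-5-ethenyl-2-methyl-4-(triethylsilyloxy)cyclohexan-1-one, via trimethylsilyl enol ether 8 (not isolated)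
Conditions: CuBr·SMe2 (10 mol%), Me3SiCl, THF, −78 °C; then K2CO3, MeOH, 0 °C→rt
Reagents that add atoms: none
Why: Copper-catalysed, Me3SiCl-accelerated conjugate addition of the vinyl Grignard reagent proceeds by axial attack on the half-chair with pseudoaxial C1 silyloxy and pseudoequatorial C3 methyl, so vinyl enters C6 anti to the C1 oxygen, and the K2CO3/MeOH treatment cleaves the enol ether and epimerises C3 to the all-equatorial ketone (thermodynamic control anchored by the trans-diequatorial C1/C6 pair), which places methyl cis to the C1 oxygen.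

Step 6
Reactants: 9 (2S,4R,5S)-5-ethenyl-2-methyl-4-(triethylsilyloxy)cyclohexan-1-one
Product: 10 (1R,2S,4R,5S)-5-ethenyl-2-methyl-4-(triethylsilyloxy)cyclohexan-1-ol
Conditions: LiBH(s-Bu)3, THF, −78 °C; then aq. NaOH, H2O2, 0 °C
Reagents that add atoms: none
Why: The bulky trialkylborohydride (L-Selectride reduction) attacks the conformationally fixed 2-methylcyclohexanone from the equatorial direction, which gives the axial C4 alcohol cis to the equatorial C3 methyl.

Step 7
Reactants: 10 (1R,2S,4R,5S)-5-ethenyl-2-methyl-4-(triethylsilyloxy)cyclohexan-1-ol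
Product: 11 tert-butyl{[(1R,2S,4R,5S)-5-ethenyl-2-methyl-4-(triethylsilyloxy)cyclohexyl]oxy}dimethylsilane
Conditions: t-BuMe2SiOTf, 2,6-lutidine, CH2Cl2, −78→0 °C
Reagents that add atoms: tert-butyldimethylsilyl trifluoromethanesulfonate, CC(C)(C)[Si](C)(C)OS(=O)(=O)C(F)(F)F
Why: Silylation with the silyl triflate and a hindered base protects the hindered axial C4 alcohol at low temperature without exchanging the triethylsilyl ether.

Step 8
Reactants: 11 tert-butyl{[(1R,2S,4R,5S)-5-ethenyl-2-methyl-4-(triethylsilyloxy)cyclohexyl]oxy}dimethylsilane; 12 trimethylaluminium; 13 3-methylbut-2-enoyl chloride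
Product: 16 (6R)-6-[(1S,2R,4S,5R)-5-(tert-butyldimethylsilyloxy)-4-methyl-2-(triethylsilyloxy)cyclohexyl]-2-methylhept-2-en-4-one, via alkyldimethylalane 14 (not isolated), via alkylzinc triflate 15 (not isolated)
Conditions: 12 (2 equiv), (+)-bis(1-neomenthylindenyl)zirconium dichloride (10 mol%), CH2Cl2, 0→23 °C; evaporate volatiles; Zn(OTf)2, THF, 23 °C; Pd(PPh3)4 (5 mol%), 13 (3 equiv), 0→23 °C
Reagents that add atoms: none
Why: The cationic methylzirconocene generated from the zirconium dichloride and Me3Al inserts the C6 vinyl group with methyl delivered to the internal carbon (C7) and zirconium to the terminal carbon (C8), and exchange with aluminium releases alane 14 and returns the catalyst; after excess Me3Al is pumped off, Zn(OTf)2 converts 14 into alkylzinc 15, which enters a palladium cycle (oxidative addition of acid chloride 13 to zerovalent palladium, transmetalation, reductive elimination) that forms C8–C9. The closest known reaction type is the zirconium-catalysed asymmetric carboalumination of terminal alkenes telescoped with zinc-mediated palladium-catalysed coupling of the resulting alkylalane, used here in its acylative form (Negishi ketone synthesis from an alkylzinc and an acid chloride). No ring is closed. The one new stereocentre, C7, is set by the chiral indenyl ligands: the (−)-complex is known to turn 1-alkenes into (R)-2-methylalkan-1-ols after oxidation, so the (+)-antipode is the one that should place methyl on the face corresponding to 7R in 16. The step needs methyl-internal regioselectivity, catalyst control of the alkene face next to the C6 branch, and chemoselectivity. The substrate secures these by offering a single, monosubstituted alkene and only silyl ether oxygens, which neither quench the alane nor bind zirconium strongly, while the β,β-dimethyl enone formed is a poor acceptor for further organometallic addition; 13 is used in excess because residual aluminium-bound methyl groups also consume it.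

Step 9
Reactants: 16 (6R)-6-[(1S,2R,4S,5R)-5-(tert-butyldimethylsilyloxy)-4-methyl-2-(triethylsilyloxy)cyclohexyl]-2-methylhept-2-en-4-one
Product: 17 (4R,6R)-6-[(1S,2R,4S,5R)-5-(tert-butyldimethylsilyloxy)-4-methyl-2-(triethylsilyloxy)cyclohexyl]-2-methylhept-2-en-4-ol
Conditions: (S)-1-methyl-3,3-diphenyltetrahydro-1H,3H-pyrrolo[1,2-c][1,3,2]oxazaborole (0.3 equiv), catecholborane, toluene, −78 °C
Reagents that add atoms: none
Why: In this Corey–Bakshi–Shibata reduction the oxazaborolidine–borane complex binds the C9 ketone with the 2-methylprop-1-enyl group as the large substituent, so the (S)-catalyst should deliver hydride under reagent control to give the (9R)-allylic alcohol, and catecholborane at low temperature avoids hydroboration of the trisubstituted alkene.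

Step 10
Reactants: 17 (4R,6R)-6-[(1S,2R,4S,5R)-5-(tert-butyldimethylsilyloxy)-4-methyl-2-(triethylsilyloxy)cyclohexyl]-2-methylhept-2-en-4-ol
Product: 18 (4R,6R)-6-[(1S,2R,4S,5R)-5-(tert-butyldimethylsilyloxy)-4-methyl-2-(triethylsilyloxy)cyclohexyl]-2-methylhept-2-en-4-yl acetate
Conditions: Ac2O, pyridine, DMAP (cat.), CH2Cl2, 0 °C→rt
Reagents that add atoms: acetic anhydride, CC(=O)OC(C)=O
Why: DMAP-catalysed acetylation of the only free hydroxyl proceeds at oxygen under basic, non-ionising conditions, so the C9 configuration is retained.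

Step 11
Reactants: 18 (4R,6R)-6-[(1S,2R,4S,5R)-5-(tert-butyldimethylsilyloxy)-4-methyl-2-(triethylsilyloxy)cyclohexyl]-2-methylhept-2-en-4-yl acetate
Product: 19 (4R,6R)-6-[(1S,2R,4S,5R)-5-(tert-butyldimethylsilyloxy)-2-hydroxy-4-methylcyclohexyl]-2-methylhept-2-en-4-yl acetate
Conditions: HF·pyridine, pyridine, THF, 0 °C
Reagents that add atoms: none
Why: Selective silyl ether cleavage with pyridine-buffered HF·pyridine removes the more labile equatorial triethylsilyl ether at C1, while the hindered axial tert-butyldimethylsilyl ether and the allylic acetate survive the nearly neutral medium.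

Step 12
Reactants: 19 (4R,6R)-6-[(1S,2R,4S,5R)-5-(tert-butyldimethylsilyloxy)-2-hydroxy-4-methylcyclohexyl]-2-methylhept-2-en-4-yl acetate; 20 angelic acid
Product: 22 (1R,2S,4R,5S)-2-[(2R,4R)-4-acetoxy-6-methylhept-5-en-2-yl]-4-(tert-butyldimethylsilyloxy)-5-methylcyclohexyl (2Z)-2-methylbut-2-enoate, via mixed anhydride 21 (not isolated)
Conditions: 20, 2,4,6-Cl3C6H2COCl, Et3N, toluene, rt; then 19, toluene, 80 °C
Reagents that add atoms: none
Why: Yamaguchi-type esterification through the 2,4,6-trichlorobenzoyl mixed anhydride acylates the C1 alcohol at the unhindered angeloyl carbonyl without a nucleophilic catalyst, the conditions known to suppress Z to E isomerisation to the tiglate.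

Step 13
Reactants: 22 (1R,2S,4R,5S)-2-[(2R,4R)-4-acetoxy-6-methylhept-5-en-2-yl]-4-(tert-butyldimethylsilyloxy)-5-methylcyclohexyl (2Z)-2-methylbut-2-enoate
Product: 23 (1R,2S,4R,5S)-2-[(2R,4R)-4-acetoxy-6-methylhept-5-en-2-yl]-4-hydroxy-5-methylcyclohexyl (2Z)-2-methylbut-2-enoate
Conditions: HF·pyridine, pyridine, THF, 0 °C→rt
Reagents that add atoms: none
Why: Fluoride-mediated desilylation in a pyridine-buffered medium frees the C4 hydroxyl without ester cleavage, acyl migration (the C1 and C4 oxygens are 1,4-related) or ionisation of the allylic acetate, which should give the target.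

Compound list
1 | 1,4-dioxaspiro[4.5]dec-6-en-8-one | O=C1C=CC2(CC1)OCCO2 | starting material
2 | (8R)-1,4-dioxaspiro[4.5]dec-6-en-8-ol | O[C@H]1C=CC2(OCCO2)CC1 | intermediate
3 | (4R)-4-hydroxycyclohex-2-en-1-one | O=C1C=C[C@H](O)CC1 | intermediate
4 | (4R)-4-(triethylsilyloxy)cyclohex-2-en-1-one | O=C1C=C[C@H](O[Si](CC)(CC)CC)CC1 | intermediate
5 | lithium (4R)-4-(triethylsilyloxy)cyclohexa-1,5-dien-1-olate (α′ dienolate of 4) | [Li]OC1=CC[C@@H](O[Si](CC)(CC)CC)C=C1 | intermediate
6 | (4R,6R)-6-methyl-4-(triethylsilyloxy)cyclohex-2-en-1-one (methyl trans to silyloxy) | C[C@@H]1C[C@@H](O[Si](CC)(CC)CC)C=CC1=O | intermediate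
7 | vinylmagnesium bromide | C=C[Mg]Br | starting material
8 | 3-ethenyl-6-methyl-4-(triethylsilyloxy)-1-(trimethylsilyloxy)cyclohex-1-ene (4R; vinyl and methyl both trans to the C4 silyloxy group) | C[C@@H]1C[C@@H](O[Si](CC)(CC)CC)[C@H](C=C)C=C1O[Si](C)(C)C | intermediate
9 | (2S,4R,5S)-5-ethenyl-2-methyl-4-(triethylsilyloxy)cyclohexan-1-one | CC[Si](CC)(CC)O[C@@H]1C[C@H](C)C(=O)C[C@H]1C=C | intermediate
10 | (1R,2S,4R,5S)-5-ethenyl-2-methyl-4-(triethylsilyloxy)cyclohexan-1-ol | CC[Si](CC)(CC)O[C@@H]1C[C@H](C)[C@H](O)C[C@H]1C=C | intermediate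
11 | tert-butyl{[(1R,2S,4R,5S)-5-ethenyl-2-methyl-4-(triethylsilyloxy)cyclohexyl]oxy}dimethylsilane (key-step precursor) | CC[Si](CC)(CC)O[C@@H]1C[C@H](C)[C@H](O[Si](C)(C)C(C)(C)C)C[C@H]1C=C | intermediate
12 | trimethylaluminium | C[Al](C)C | starting material
13 | 3-methylbut-2-enoyl chloride | CC(C)=CC(Cl)=O | starting material
14 | dimethyl{2-[5-(tert-butyldimethylsilyloxy)-4-methyl-2-(triethylsilyloxy)cyclohexyl]propyl}alane (C8 alane, C7 and ring configured as in 16) | CC[Si](CC)(CC)O[C@@H]1C[C@H](C)[C@H](O[Si](C)(C)C(C)(C)C)C[C@H]1[C@H](C)C[Al](C)C | intermediate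
15 | {2-[5-(tert-butyldimethylsilyloxy)-4-methyl-2-(triethylsilyloxy)cyclohexyl]propyl}zinc trifluoromethanesulfonate (C8 zinc reagent, C7 and ring configured as in 16) | CC[Si](CC)(CC)O[C@@H]1C[C@H](C)[C@H](O[Si](C)(C)C(C)(C)C)C[C@H]1[C@H](C)C[Zn]OS(=O)(=O)C(F)(F)F | intermediate
16 | (6R)-6-[(1S,2R,4S,5R)-5-(tert-butyldimethylsilyloxy)-4-methyl-2-(triethylsilyloxy)cyclohexyl]-2-methylhept-2-en-4-one (key-step product) | CC[Si](CC)(CC)O[C@@H]1C[C@H](C)[C@H](O[Si](C)(C)C(C)(C)C)C[C@H]1[C@H](C)CC(=O)C=C(C)C | intermediate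
17 | (4R,6R)-6-[(1S,2R,4S,5R)-5-(tert-butyldimethylsilyloxy)-4-methyl-2-(triethylsilyloxy)cyclohexyl]-2-methylhept-2-en-4-ol | CC[Si](CC)(CC)O[C@@H]1C[C@H](C)[C@H](O[Si](C)(C)C(C)(C)C)C[C@H]1[C@H](C)C[C@H](C=C(C)C)O | intermediate
18 | (4R,6R)-6-[(1S,2R,4S,5R)-5-(tert-butyldimethylsilyloxy)-4-methyl-2-(triethylsilyloxy)cyclohexyl]-2-methylhept-2-en-4-yl acetate | CC[Si](CC)(CC)O[C@@H]1C[C@H](C)[C@H](O[Si](C)(C)C(C)(C)C)C[C@H]1[C@H](C)C[C@H](C=C(C)C)OC(C)=O | intermediate
19 | (4R,6R)-6-[(1S,2R,4S,5R)-5-(tert-butyldimethylsilyloxy)-2-hydroxy-4-methylcyclohexyl]-2-methylhept-2-en-4-yl acetate | O[C@@H]1C[C@H](C)[C@H](O[Si](C)(C)C(C)(C)C)C[C@H]1[C@H](C)C[C@H](C=C(C)C)OC(C)=O | intermediate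
20 | angelic acid, (2Z)-2-methylbut-2-enoic acid | C/C=C(/C)C(O)=O | starting material
21 | (2Z)-2-methylbut-2-enoic 2,4,6-trichlorobenzoic anhydride | C/C=C(/C)C(=O)OC(=O)c1c(Cl)cc(Cl)cc1Cl | intermediate
22 | (1R,2S,4R,5S)-2-[(2R,4R)-4-acetoxy-6-methylhept-5-en-2-yl]-4-(tert-butyldimethylsilyloxy)-5-methylcyclohexyl (2Z)-2-methylbut-2-enoate | C/C=C(/C)C(=O)O[C@@H]1C[C@H](C)[C@H](O[Si](C)(C)C(C)(C)C)C[C@H]1[C@H](C)C[C@H](C=C(C)C)OC(C)=O | intermediate
23 | (1R,2S,4R,5S)-2-[(2R,4R)-4-acetoxy-6-methylhept-5-en-2-yl]-4-hydroxy-5-methylcyclohexyl (2Z)-2-methylbut-2-enoate (CNP0237033.1) | C/C=C(/C)C(=O)O[C@@H]1C[C@H](C)[C@H](O)C[C@H]1[C@H](C)C[C@H](C=C(C)C)OC(C)=O | target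

Total step count: 13. Longest linear sequence: 13 steps (1 to 23); 7, 12, 13 and 20 are commercial and enter directly.

Steps most likely to fail

Step 8. The methylalumination may be slow or poorly face-selective next to the C6 branch if the catalyst works against the substrate bias. The triethylsilyl ether may be lost to the Lewis-acidic mixture, or aluminium-bound methyl groups may consume the acid chloride so that little ketone forms. The fallback uses known chemistry only, sets out from 11 and returns at 16. Wacker oxidation of the vinyl group (PdCl2, CuCl, O2, DMF–H2O) should give the C7 methyl ketone F1. Horner–Wadsworth–Emmons reaction with triethyl phosphonoacetate and NaH gives the (E)-enoate F2. Copper hydride-catalysed asymmetric conjugate reduction (Cu(OAc)2, the p-Tol-BINAP antipode matched to 7R, polymethylhydrosiloxane, t-BuOH, toluene) then sets C7 under ligand control in the saturated ester F3. MeNH(OMe)·HCl with i-PrMgCl converts this into the Weinreb amide F4, and 2-methylprop-1-enylmagnesium bromide in THF delivers enone 16.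

Step 9. The oxazaborolidine may not discriminate well between the 2-methylprop-1-enyl group and the β-branched C8 chain, or borane may add to the trisubstituted alkene. The fallback sets out from 16 and returns at 18. Luche reduction (NaBH4, CeCl3, MeOH, −78 °C) should give 17 together with its C9 epimer, the (9S)-alcohol F5. After chromatographic separation, 17 is acetylated as in step 10, and F5 is converted into the same acetate 18 with inversion by a Mitsunobu reaction with acetic acid (PPh3, diisopropyl azodicarboxylate, toluene, 0 °C).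

Step 12. The activated angeloyl unit may isomerise from Z to E (tiglate formation), or acylation of the hindered C1 alcohol may stall. The fallback sets out from 19 and returns at 22. Carbodiimide esterification (N,N'-dicyclohexylcarbodiimide, DMAP, CH2Cl2) with 2-[bis(2,2,2-trifluoroethoxy)phosphoryl]propanoic acid gives the phosphonopropanoate ester F6. Still–Gennari olefination with acetaldehyde (KN(SiMe3)2, 18-crown-6, THF, −78 °C) then builds the (Z)-2-methylbut-2-enoate on the molecule and gives 22.

Further compounds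
F1 | step 8 | 1-[(1R,2R,4S,5R)-5-(tert-butyldimethylsilyloxy)-4-methyl-2-(triethylsilyloxy)cyclohexyl]ethan-1-one | CC[Si](CC)(CC)O[C@@H]1C[C@H](C)[C@H](O[Si](C)(C)C(C)(C)C)C[C@H]1C(C)=O
F2 | step 8 | ethyl (2E)-3-[(1S,2R,4S,5R)-5-(tert-butyldimethylsilyloxy)-4-methyl-2-(triethylsilyloxy)cyclohexyl]but-2-enoate | CC[Si](CC)(CC)O[C@@H]1C[C@H](C)[C@H](O[Si](C)(C)C(C)(C)C)C[C@H]1/C(C)=C/C(=O)OCC
F3 | step 8 | ethyl (3R)-3-[(1S,2R,4S,5R)-5-(tert-butyldimethylsilyloxy)-4-methyl-2-(triethylsilyloxy)cyclohexyl]butanoate | CC[Si](CC)(CC)O[C@@H]1C[C@H](C)[C@H](O[Si](C)(C)C(C)(C)C)C[C@H]1[C@H](C)CC(=O)OCC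
F4 | step 8 | (3R)-3-[(1S,2R,4S,5R)-5-(tert-butyldimethylsilyloxy)-4-methyl-2-(triethylsilyloxy)cyclohexyl]-N-methoxy-N-methylbutanamide | CC[Si](CC)(CC)O[C@@H]1C[C@H](C)[C@H](O[Si](C)(C)C(C)(C)C)C[C@H]1[C@H](C)CC(=O)N(C)OC
F5 | step 9 | (4S,6R)-6-[(1S,2R,4S,5R)-5-(tert-butyldimethylsilyloxy)-4-methyl-2-(triethylsilyloxy)cyclohexyl]-2-methylhept-2-en-4-ol | CC[Si](CC)(CC)O[C@@H]1C[C@H](C)[C@H](O[Si](C)(C)C(C)(C)C)C[C@H]1[C@H](C)C[C@@H](C=C(C)C)O
F6 | step 12 | (1R,2S,4R,5S)-2-[(2R,4R)-4-acetoxy-6-methylhept-5-en-2-yl]-4-(tert-butyldimethylsilyloxy)-5-methylcyclohexyl 2-[bis(2,2,2-trifluoroethoxy)phosphoryl]propanoate | CC(C(=O)O[C@@H]1C[C@H](C)[C@H](O[Si](C)(C)C(C)(C)C)C[C@H]1[C@H](C)C[C@H](C=C(C)C)OC(C)=O)P(=O)(OCC(F)(F)F)OCC(F)(F)F
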